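The numbers in the tables were generated by integration for an exercise; scatter was added.

Q goes partly astray.

| flask | D | J | Q | remark | time |
|---|---|---|---|---|---|
| birch | 5 mM | 5 mM | 10 mM | run made earlier |  |
| maple | 5 mM | 5 mM | 22 mM | run made earlier |  |
| flask | 5.0 mM | 5.0 mM | 15.0 mM |  | 40 min |

| run | time / min | Z / % | J / % |
|---|---|---|---|
| birch | 4.00 | 62.8 | 18.6 |
| birch | 6.00 | 62.5 | 18.6 |
| birch | 10.0 | 62.5 | 18.0 |
| birch | 20.0 | 63.2 | 17.9 |
| birch | 30.0 | 62.6 | 18.2 |
| birch | 50.0 | 62.3 | 18.1 |
| maple | 3.00 | 84.3 | 7.7 |
| maple | 10.0 | 84.8 | 6.1 |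
| maple | 15.0 | 84.7 | 6.4 |
| maple | 25.0 | 84.7 | 6.7 |
| maple | 40.0 | 85.1 | 6.8 |
| maple | 50.0 | 84.7 | 6.8 |

(readings scatter by 0.3 percentage points)

- Q is single-handed; D and J are mirror images of each other, charged as a racemate, each of them at the stated concentration
- the earlier runs were read with a standard deviation of 0.3 percentage points
- the handed part of Q does not stay in what it makes, so the products of the two hands are mirror images too

- the Z standing at 40 min, as a percentage of the D and J together charged
- the J standing at 40 min, as a percentage of the D and J together charged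

The bench rule for a substrate whose hands interconvert (dynamic kinetic resolution) is one Z per Q until the pair of 0.0100 M is used up. Interconversion is indicated because birch reads Z at 62.3%, more than the 50.0% that D could supply. Applied to the flask, where cQ over the pair is 1.50, the rule turns the whole pair into Z. The readings fall short of it, however: at a ratio of 1.00, birch reads 62.3%, and even at 2.20, higher than the flask's ratio, maple reads 84.7%, so the rule's border lies above both runs. Birch reads 62.8% at 4.00 min and 62.3% at 50.0 min, and maple reads 84.3% at 3.00 min and 84.7% at 50.0 min, so the last readings serve as plateaus.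

Let cW be the Q charged but not found in Z, the charged cQ − cZ. The quotient cZ/(cJ·cW) reads 0.913 mM⁻¹ in birch and 0.921 mM⁻¹ in maple; their mean is the waste quotient K, read as 0.917 mM⁻¹. Taking cD equal to cJ, and Z with these two as the whole charge, gives cJ = charge/(K·cW + 2), but cW itself grows with cJ, so each answer goes back in. Starting from cJ at zero, J comes out at 15.2%, then 10.7%, then 11.7%. This reckoning, separate from the forecast's, stops there, with Z at 76.6%.

The forecast says Z 76.2% (73.5% to 78.5%) and J 11.2% (9.9% to 12.6%), on the ground that “the plateau behaves like a constant ratio”; its J lies 0.50 percentage points below that of the reckoning above.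

The flask gives Z 76.3% and J 11.1%.

    Q + D → Z (k = 16.8 M⁻¹ s⁻¹)
    Q + J → E (k = 0.0880 M⁻¹ s⁻¹)
    D ⇌ G (K = 0.0350, k = 0.0353 s⁻¹)
    J ⇌ G (K = 0.0350, k = 0.0353 s⁻¹)
    Q → X (k = 0.0194 s⁻¹)

At 0.119 min the flask uses Q for Z just 1.2 times as fast as it loses Q to X, and by that loss Q then has a half-life of 0.60 min. By 20.0 min Q stands at 0% and X at 7.26 mM, while D and J stand at 11.1% each. The flask's own values put the waste quotient at 0.933 mM⁻¹. For the same flask charged with 3.8 mM of Q, the waste quotient of 0.917 mM⁻¹ gives J at 35.5%, and J there stands at 35.0%.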